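The data are calculated for an exercise; scatter was added.

**Forks.** In a one-step world every mole of starting material would become side product, and one clock would do. This flask has forks, so follow the starting material, the limiting reagent, through a ledger.

| setting | ochre | violet | teal | south-west | north-west | south | north-east |
|---|---|---|---|---|---|---|---|
| starting material | 0.10 M | 0.10 M | 0.10 M | 0.10 M | 0.10 M (fed, over 2.5 min) | 0.10 M (in portions, 5, over 2.5 min) | 0.10 M |
| coupling partner | 0.12 M | 0.12 M | 0.12 M | 0.120 M (fed, over 2.5 min) | 0.120 M | 0.120 M | 0.120 M |
| capture agent | 0.10 M | 0.050 M | 0.075 M | 0.100 M | 0.100 M | 0.100 M | 0.100 M |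
| protic impurity | 0.020 M | 0.020 M | 0.020 M | 0.0200 M | 0.0200 M | 0.0200 M | 0.0200 M |
| remark | run made earlier | run made earlier | run made earlier | all else is in the flask from the start; the feed brings no volume worth counting | all else is in the flask from the start; the feed brings no volume worth counting | first portion at the start, last at 2.5 min | everything together at the start |
| time |  |  |  | 4.0 min | 4.0 min | 4.0 min | 4.0 min |

| run | time / min | side product / % | target / % |
|---|---|---|---|
| ochre | 0.333 | 5.3 | 0.8 |
| ochre | 0.667 | 12.3 | 1.1 |
| ochre | 1.50 | 24.1 | 2.2 |
| ochre | 4.00 | 41.7 | 4.2 |
| violet | 0.333 | 5.9 | 0 |
| violet | 0.667 | 12.3 | 0.9 |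
| violet | 1.50 | 24.2 | 2.4 |
| violet | 4.00 | 43.2 | 4.5 |
| teal | 0.333 | 5.6 | 0.3 |
| teal | 0.667 | 12.2 | 1.1 |
| teal | 1.50 | 24.2 | 2.5 |
| teal | 4.00 | 42.1 | 3.8 |

(standard deviation of a reading: 0.3 percentage points)

- which flask leads in amount of side product, in percent of the starting material charged ("all alike" within 1.5 percentage points) (south-west / north-west / south / north-east / all alike)
- how much side product is there at the end, in percent of the starting material charged: south-west
- how much side product is there at the end, in percent of the starting material charged: north-west
- how much side product is there at the end, in percent of the starting material charged: south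
- how much side product is there at the end, in percent of the starting material charged: north-east

- the numbers in the tables scatter with a standard deviation of 0.3 percentage points
- on the list of suspects stand: starting material <-> intermediate A; starting material + coupling partner <-> intermediate B; intermediate A -> side product; coupling partner + intermediate A -> target; capture agent + intermediate A -> trapped intermediate; starting material + protic impurity -> quenched substrate

**The ledger.** Take the ochre run at 4.00 min. Each protic impurity can take one starting material, so that entry is at most 20.0 % of the charge. Side product stands at 41.7 % and target at 4.2 %, which leaves at least 34.1 % open, among starting material, the intermediates and the trapped intermediate. Going from 0.10 M to 0.050 M of capture agent moves side product by 1.5 percentage points.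

**The share.** In the ochre run at 4.00 min, side product is at most 0.521 of the charge that escapes the impurity: call this the escape share.

**My reckoning.** North-east is the ochre recipe, so I expect 41.7 % again. In north-west and south the starting material arrives on average at 1.25 min, so it has had 2.75 min in the flask, and the ochre readings, read between their points, give 32.9 %. I expect south-west to lead, but the runs cannot size it: [coupling partner] stood at 0.12 M in each.

**The forecast.** It names south-west as leader, with 44.5 % there, 42 % in north-east, and 35 % and 35.5 % in north-west and south, both higher than my figure. Its ground for the leader: “Slow partner feed should raise it slightly”.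

**The result.** South-west leads with 46.8 %, ahead of north-east at 41.6 %, north-west at 33.7 % and south at 33.2 %, and the forecast stands within its tolerance on each. At 4.00 min south-west holds 17.6 % as quenched substrate, inside the entry of 20.0 %. The escape share on the 82.4 % that escaped gives 42.9 %, and south-west shows 3.9 points more.

    starting material ⇌ intermediate A (K = 0.610, k = 0.0470 s⁻¹)
    starting material + coupling partner ⇌ intermediate B (K = 8.70 M⁻¹, k = 0.0730 M⁻¹ s⁻¹)
    intermediate A → side product (k = 0.0140 s⁻¹)
    coupling partner + intermediate A → target (k = 0.0130 M⁻¹ s⁻¹)
    capture agent + intermediate A → trapped intermediate (k = 0.0240 M⁻¹ s⁻¹)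
    starting material + protic impurity → quenched substrate (k = 0.310 M⁻¹ s⁻¹)

**Less impurity.** Take south-west with 0.0080 M of protic impurity. There 7.22 % ends as quenched substrate, and the escape share on the 92.8 % that escaped gives 48.3 %. The computed flask gives 51.7 %, which is 3.4 points more.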